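**Plan**

1. Retrosynthesis cuts the O1–C2 bond of the dihydrofuran ring first. The isopropenyl carbon on C2 is β to O1 and can carry a tertiary cation, so O1/C2/isopropenyl is the 1,2-oxygen-shifted, deprotonated form of the O1–C(CH3)2–C3 unit of a six-membered 2,2-dimethylchroman with a leaving group on C3.
2. Next cuts: the ester C–O bond (anti opening of a (3R,4R)-3,4-epoxychroman by the acid), the epoxide (back to the chromene encecalin), and the pyran ring (back to an aryl 1,1-dimethylpropargyl ether of 4-hydroxy-2-methoxyacetophenone).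
3. The acid is cut at C–CO2H: (Z)-2-iodobut-2-en-1-ol from crotonaldehyde is carboxylated through its O,C-dilithio derivative and then O-acetylated.
4. Forward: the benzene ring is bought; the temporary pyran ring arises by Claisen shift and oxa-6π closure; the oxirane is fused on and opened by the acid; in the last step the pyran ring contracts to the furan ring, and the O–C(CH3)2 bond, which is not in the target, is cleaved to the isopropenyl group.
5. Stereochemistry: the Jacobsen epoxidation sets both carbons; SN2 opening inverts chroman C4 (C3 of the target, S); the oxygen shift inverts chroman C3 (C2 of the target, R), so the trans hydroxy ester gives the trans product; the Z alkene comes from the Z iodide with retention.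

Key step: step 9

Assumption: the SMILES is read as the trans-(2R,3S) dihydrobenzofuran with a Z alkene in the ester (CO2R cis to CH3, angelate type); compounds 1, 2 and 8 are taken as commercial.

**Route**

Step 1
Reactants: 1 1-(4-hydroxy-2-methoxyphenyl)ethan-1-one; 2 3-chloro-3-methylbut-1-yne
Product: 3 1-{2-methoxy-4-[(2-methylbut-3-yn-2-yl)oxy]phenyl}ethan-1-one
Conditions: K2CO3, KI (cat.), CuI (cat.), acetone, reflux
Reagents that add atoms: none
Why: CuI-assisted Williamson-type O-alkylation of the phenoxide with the tertiary propargylic chloride is the standard entry to aryl 1,1-dimethylpropargyl ethers and tolerates para-acyl phenols; no stereocentre is formed.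

Step 2
Reactants: 3 1-{2-methoxy-4-[(2-methylbut-3-yn-2-yl)oxy]phenyl}ethan-1-one
Product: 6 encecalin [1-(7-methoxy-2,2-dimethyl-2H-chromen-6-yl)ethan-1-one], via allenylphenol 4 (not isolated), via o-quinone methide 5 (not isolated)
Conditions: N,N-diethylaniline, 190 °C
Reagents that add atoms: none
Why: Aryl propargyl Claisen rearrangement ([3,3] shift) to the ortho carbon para to the methoxy group (the other ortho carbon is flanked by OH and OMe) gives after enolisation allenylphenol 4, a [1,5]-hydrogen shift gives o-quinone methide 5 and oxa-6π electrocyclisation closes the pyran ring, which is the classical 2,2-dimethylchromene synthesis; no stereocentre is formed.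

Step 3
Reactants: 6 encecalin
Product: 7 1-[(3R,4R)-3,4-epoxy-7-methoxy-2,2-dimethyl-3,4-dihydro-2H-chromen-6-yl]ethan-1-one
Conditions: (R,R)-(salen)MnCl [Jacobsen catalyst, C36H52ClMnN2O2, salen = N,N'-bis(3,5-di-tert-butylsalicylidene)cyclohexane-1,2-diaminate, trivalent manganese] (4 mol%), aq. NaOCl (Na2HPO4 buffer, pH 11.3), 4-phenylpyridine N-oxide (20 mol%), CH2Cl2, 0 °C
Reagents that add atoms: sodium hypochlorite, [Na+].[O-]Cl
Why: Jacobsen–Katsuki epoxidation, for which the aryl-conjugated cis alkene of 2,2-dimethylchromenes is among the best substrates: side-on approach of the C3=C4 bond to the Mn=O oxidant (pentavalent manganese) of the (R,R)-catalyst should give the (3R,4R)-epoxide (the (S,S)-catalyst is known to give (3S,4S)-epoxychromans), so both stereocentres are set by the catalyst, and the cold buffered two-phase medium should spare the methyl ketone from haloform cleavage.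

Step 4
Reactants: 8 (E)-but-2-enal (crotonaldehyde)
Product: 9 (Z)-2-iodobut-2-enal
Conditions: I2, K2CO3, DMAP (cat.), THF/H2O (1:1), rt
Reagents that add atoms: iodine, II
Why: Amine-catalysed α-iodination of an enal (conjugate addition of DMAP, iodination of the enolate, E1cB loss of DMAP, a Baylis–Hillman-type addition–elimination) gives the more stable geometry with CHO trans to CH3, which places iodine cis to the methyl group (Z).

Step 5
Reactants: 9 (Z)-2-iodobut-2-enal
Product: 10 (Z)-2-iodobut-2-en-1-ol
Conditions: NaBH4, THF/H2O (9:1), 0 °C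
Reagents that add atoms: none
Why: Borohydride 1,2-reduction of the aldehyde; the alkene geometry is not touched and no stereocentre is formed.

Step 6
Reactants: 10 (Z)-2-iodobut-2-en-1-ol
Product: 12 (Z)-2-(hydroxymethyl)but-2-enoic acid, via dilithio species 11 (not isolated)
Conditions: t-BuLi (3.1 equiv), Et2O, −78 °C; then CO2 (gas), −78 °C to rt; aq. HCl work-up
Reagents that add atoms: carbon dioxide, O=C=O
Why: The first equivalent of t-BuLi deprotonates the hydroxyl group and the next two effect iodine–lithium exchange (the second destroys t-BuI) to give the O,C-dilithio species 11 of the 2-lithioallyl alkoxide type; alkenyllithiums keep their configuration at −78 °C and are carboxylated with retention, so CO2H replaces iodine cis to the methyl group (Z).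

Step 7
Reactants: 12 (Z)-2-(hydroxymethyl)but-2-enoic acid
Product: 13 (Z)-2-(acetoxymethyl)but-2-enoic acid
Conditions: Ac2O, pyridine, CH2Cl2, 0 °C to rt; aqueous work-up
Reagents that add atoms: acetic anhydride, CC(=O)OC(C)=O
Why: Plain O-acetylation of the primary allylic alcohol; pyridine is used without DMAP so that no strongly nucleophilic amine adds SN2′ to the 2-(acyloxymethyl)but-2-enoate unit and scrambles the alkene geometry.

Step 8
Reactants: 7 1-[(3R,4R)-3,4-epoxy-7-methoxy-2,2-dimethyl-3,4-dihydro-2H-chromen-6-yl]ethan-1-one (used crude); 13 (Z)-2-(acetoxymethyl)but-2-enoic acid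
Product: 14 (3R,4S)-6-acetyl-3-hydroxy-7-methoxy-2,2-dimethyl-3,4-dihydro-2H-chromen-4-yl (2Z)-2-[(acetyloxy)methyl]but-2-enoate
Conditions: 13 (1.3 equiv), i-Pr2NEt (0.3 equiv), MeCN, 40 °C
Reagents that add atoms: none
Why: Base-buffered carboxylic acid opening of an epoxide (SN2): the carboxylate attacks the benzylic C4, activated by the para-methoxy group, and not the neopentyl-like C3 next to the gem-dimethyl carbon, from the face opposite the epoxide oxygen, so C4 is inverted and C3 keeps its configuration to give the trans (3R,4S) hydroxy ester, while the non-nucleophilic amine and the mild temperature should suppress ionisation to the benzylic cation and acyl migration to O3.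

Step 9
Reactants: 14 (3R,4S)-6-acetyl-3-hydroxy-7-methoxy-2,2-dimethyl-3,4-dihydro-2H-chromen-4-yl (2Z)-2-[(acetyloxy)methyl]but-2-enoate
Product: 17 (2R,3S)-5-acetyl-6-methoxy-2-(prop-1-en-2-yl)-2,3-dihydro-1-benzofuran-3-yl (2Z)-2-[(acetyloxy)methyl]but-2-enoate, via triflate 15 (not isolated), via oxiranium triflate 16 (not isolated)
Conditions: Tf2O (1.1 equiv), 2,6-lutidine (3 equiv), CH2Cl2, −78 °C to rt
Reagents that add atoms: none
Why: Triflation of the C3 hydroxyl gives 15, in whose trans-diequatorial half-chair the C3–OTf bond is antiperiplanar to the ring bond C2–O1; the aryl oxygen therefore displaces triflate from the back to give the bridged oxiranium ion 16, and its O–C(CH3)2 bond then breaks at the tertiary carbon with loss of a methyl proton to 2,6-lutidine, which leaves the isopropenyl group. The closest known reaction type is the aryl-oxygen 1,2-shift (Wagner–Meerwein type) ring contraction of activated 2,2-dimethylchroman-3-ols to 2-isopropenyl-2,3-dihydrobenzofurans, as in the decursinol-to-marmesin type rearrangements. The furan ring closes in the 5-exo-tet mode (O1 onto C3 with triflate leaving outside the ring) and the transient oxiranium ring in the 3-exo-tet mode. The one new stereocentre, C2 of 17 (the former chroman C3), is set by this intramolecular SN2 inversion of the (3R) carbinol carbon from the Jacobsen epoxide, which gives (2R); the ester carbon (chroman C4, now C3, S) is not touched, so the trans hydroxy ester gives the trans product. The step needs the O1 shift to win over participation of the C4 acyloxy group, a methyl shift and E2 loss of H4, and the diequatorial conformer secures this because only the C2–O1 bond is aligned with the leaving group there (acyloxy and axial methyl are aligned only in the minor diaxial conformer, H4 is gauche to the triflate). Proton loss is from a methyl group and not from the C2–H, whose carbon is part of the three-membered ring so that it cannot become antiperiplanar to the breaking C–O bond, and the 2-isopropylidene enol ether and the aromatic benzofuran should therefore not form.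

**Compound list**

1 | 1-(4-hydroxy-2-methoxyphenyl)ethan-1-one | CC(=O)c1ccc(O)cc1OC | starting material
2 | 3-chloro-3-methylbut-1-yne | CC(C)(Cl)C#C | starting material
3 | 1-{2-methoxy-4-[(2-methylbut-3-yn-2-yl)oxy]phenyl}ethan-1-one | CC(=O)c1ccc(OC(C)(C)C#C)cc1OC | intermediate
4 | 1-[4-hydroxy-2-methoxy-5-(3-methylbuta-1,2-dien-1-yl)phenyl]ethan-1-one (allenylphenol) | CC(=O)c1cc(C=C=C(C)C)c(O)cc1OC | intermediate
5 | (6Z)-4-acetyl-3-methoxy-6-(3-methylbut-2-en-1-ylidene)cyclohexa-2,4-dien-1-one (o-quinone methide) | CC(=O)C1=C/C(=C/C=C(C)C)C(=O)C=C1OC | intermediate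
6 | encecalin, 1-(7-methoxy-2,2-dimethyl-2H-chromen-6-yl)ethan-1-one | CC(=O)c1cc2C=CC(C)(C)Oc2cc1OC | intermediate
7 | 1-[(3R,4R)-3,4-epoxy-7-methoxy-2,2-dimethyl-3,4-dihydro-2H-chromen-6-yl]ethan-1-one | CC(=O)c1cc2c(cc1OC)OC(C)(C)[C@@H]1O[C@H]21 | intermediate
8 | (E)-but-2-enal (crotonaldehyde) | C/C=C/C=O | starting material
9 | (Z)-2-iodobut-2-enal (iodine cis to CH3) | C/C=C(\I)C=O | intermediate
10 | (Z)-2-iodobut-2-en-1-ol (iodine cis to CH3) | C/C=C(\I)CO | intermediate
11 | lithium (E)-2-lithiobut-2-en-1-olate (C–Li cis to CH3, geometry of 10 retained) | C/C=C(\[Li])CO[Li] | intermediate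
12 | (Z)-2-(hydroxymethyl)but-2-enoic acid (CO2H cis to CH3) | C/C=C(\C(=O)O)CO | intermediate
13 | (Z)-2-(acetoxymethyl)but-2-enoic acid (CO2H cis to CH3) | C/C=C(\C(=O)O)COC(C)=O | intermediate
14 | (3R,4S)-6-acetyl-3-hydroxy-7-methoxy-2,2-dimethyl-3,4-dihydro-2H-chromen-4-yl (2Z)-2-[(acetyloxy)methyl]but-2-enoate (trans) | CC(=O)c1cc2c(cc1OC)OC(C)(C)[C@H](O)[C@H]2OC(=O)/C(=C\C)COC(C)=O | intermediate
15 | (3R,4S)-6-acetyl-7-methoxy-2,2-dimethyl-3-{[(trifluoromethyl)sulfonyl]oxy}-3,4-dihydro-2H-chromen-4-yl (2Z)-2-[(acetyloxy)methyl]but-2-enoate | CC(=O)c1cc2c(cc1OC)OC(C)(C)[C@H](OS(=O)(=O)C(F)(F)F)[C@H]2OC(=O)/C(=C\C)COC(C)=O | intermediate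
16 | oxiranium triflate: the aryl-bound ring oxygen bridges the C(CH3)2 carbon and the former chroman C3 (inverted, configured as C2 of 17), the ester carbon is unchanged, triflate is the counter-ion | CC(=O)c1cc2c(cc1OC)[O+]1C(C)(C)[C@@H]1[C@H]2OC(=O)/C(=C\C)COC(C)=O.[O-]S(=O)(=O)C(F)(F)F | intermediate
17 | (2R,3S)-5-acetyl-6-methoxy-2-(prop-1-en-2-yl)-2,3-dihydro-1-benzofuran-3-yl (2Z)-2-[(acetyloxy)methyl]but-2-enoate | C=C(C)[C@H]1Oc2cc(OC)c(C(C)=O)cc2[C@@H]1OC(=O)/C(=C\C)COC(C)=O | target

**Step count and risks**

Total steps: 9. Longest linear sequence: 6 (steps 4, 5, 6, 7, 8, 9).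

Steps most likely to fail:

1. Step 9. The ring oxygen is para to the acetyl group and may shift too slowly. Participation of the neighbouring acyloxy group from the diaxial conformer, ionisation of the methoxy-activated benzylic ester, or elimination towards the aromatic benzofuran could then take over.
Fallback: the same O–C2 bond is formed by a different ring closure, a phenoxide opening of a vinyl epoxide. It sets out from 1 and comes back at 17.
   - Ortho-formylation of 1 (MgCl2, Et3N, paraformaldehyde, MeCN, reflux) should give 5-acetyl-2-hydroxy-4-methoxybenzaldehyde F1.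
   - Silylation (TIPSCl, imidazole, DMF) should give 5-acetyl-4-methoxy-2-[(triisopropylsilyl)oxy]benzaldehyde F2.
   - Horner–Wadsworth–Emmons olefination with lithiated diethyl (2-methylallyl)phosphonate (n-BuLi, THF/HMPA, −78 °C to rt) should give the (E)-diene 1-{2-methoxy-5-[(1E)-3-methylbuta-1,3-dien-1-yl]-4-[(triisopropylsilyl)oxy]phenyl}ethan-1-one F3.
   - Shi epoxidation with the ketone catalyst derived from L-fructose (KHSO5 as 2KHSO5·KHSO4·K2SO4, K2CO3 buffer, MeCN/dimethoxymethane/H2O, 0 °C) should epoxidise the trans-disubstituted aryl-conjugated double bond to the vinyl epoxide 1-{2-methoxy-5-[(2S,3S)-3-(prop-1-en-2-yl)oxiran-2-yl]-4-[(triisopropylsilyl)oxy]phenyl}ethan-1-one F4.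
   - TBAF (THF, 0 °C) frees the phenoxide, which should open the epoxide at the allylic carbon with inversion to close the five-membered ring and give the trans alcohol 1-[(2R,3S)-3-hydroxy-6-methoxy-2-(prop-1-en-2-yl)-2,3-dihydro-1-benzofuran-5-yl]ethan-1-one F5.
   - Steglich esterification of F5 with 13 (DCC, a little DMAP, CH2Cl2, 0 °C) gives 17.

2. Step 8. The epoxide may ionise at the methoxy-activated benzylic carbon before the carboxylate arrives, which would erode the anti selectivity, and the acyl group may migrate to O3.
Fallback: C–O bond formation is separated from acylation. It sets out from 7 and comes back at 14. Hydroxide (aq. NaOH, DMSO, 50 °C) should open the epoxide by SN2 at C4 to give the trans diol 1-[(3R,4S)-3,4-dihydroxy-7-methoxy-2,2-dimethyl-3,4-dihydro-2H-chromen-6-yl]ethan-1-one F6. Selective Steglich acylation of the less hindered benzylic 4-OH (the 3-OH is flanked by the gem-dimethyl carbon) with 13 (DCC, cat. DMAP, CH2Cl2, −20 °C) gives 14.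

3. Step 2. The Claisen shift may show poor regioselectivity, with migration to the ortho carbon between OH and OMe.
Fallback: an electrophilic, boron-templated chromenylation whose site is fixed by the para-methoxy group. It sets out from 1 and comes back at 6. PhB(OH)2 and 3-methylbut-2-enal (CC(C)=CC=O) with catalytic propionic acid in refluxing toluene (water removal) should give the benzodioxaborin 1-[7-methoxy-4-(2-methylprop-1-en-1-yl)-2-phenyl-4H-1,3,2-benzodioxaborinin-6-yl]ethan-1-one F7. On heating F7 fragments to o-quinone methide 5, which closes to 6.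

Further compounds
F1 | step 9 | 5-acetyl-2-hydroxy-4-methoxybenzaldehyde | CC(=O)c1cc(C=O)c(O)cc1OC
F2 | step 9 | 5-acetyl-4-methoxy-2-[(triisopropylsilyl)oxy]benzaldehyde | CC(=O)c1cc(C=O)c(O[Si](C(C)C)(C(C)C)C(C)C)cc1OC
F3 | step 9 | 1-{2-methoxy-5-[(1E)-3-methylbuta-1,3-dien-1-yl]-4-[(triisopropylsilyl)oxy]phenyl}ethan-1-one | CC(=O)c1cc(/C=C/C(C)=C)c(O[Si](C(C)C)(C(C)C)C(C)C)cc1OC
F4 | step 9 | 1-{2-methoxy-5-[(2S,3S)-3-(prop-1-en-2-yl)oxiran-2-yl]-4-[(triisopropylsilyl)oxy]phenyl}ethan-1-one | CC(=O)c1cc([C@@H]2O[C@H]2C(C)=C)c(O[Si](C(C)C)(C(C)C)C(C)C)cc1OC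
F5 | step 9 | 1-[(2R,3S)-3-hydroxy-6-methoxy-2-(prop-1-en-2-yl)-2,3-dihydro-1-benzofuran-5-yl]ethan-1-one | C=C(C)[C@H]1Oc2cc(OC)c(C(C)=O)cc2[C@@H]1O
F6 | step 8 | 1-[(3R,4S)-3,4-dihydroxy-7-methoxy-2,2-dimethyl-3,4-dihydro-2H-chromen-6-yl]ethan-1-one | CC(=O)c1cc2c(cc1OC)OC(C)(C)[C@H](O)[C@H]2O
F7 | step 2 | 1-[7-methoxy-4-(2-methylprop-1-en-1-yl)-2-phenyl-4H-1,3,2-benzodioxaborinin-6-yl]ethan-1-one (racemic at C4) | CC(=O)c1cc2C(C=C(C)C)OB(c3ccccc3)Oc2cc1OC
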